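We choose to count half-lives of the starting material first, and to draw the alpha run against that clock.

the same everywhere: free catalyst 11 µM; added ligand 6.7 µM
- alpha: starting material 52 mM; run made earlier
- north-east: starting material 20 mM; time 15 h
- south-east: starting material 40 mM; time 15 h
- north-west: starting material 80 mM; time 15 h
- south-west: starting material 150 mM; time 15 h

- alpha (time / h: product / %, starting material / %): 3.00: 13.8, 36.0; 6.00: 32.7, 12.5; 10.0: 49.0, 3.2; 12.0: 53.9, 1.5; 15.0: 58.7, 1.3

(standard deviation of a reading: 0.3 percentage points)

- what was read earlier has a scatter of 0.3 percentage points, one standard deviation
- steps under discussion: free catalyst + added ligand <-> idle complex; starting material -> intermediate; free catalyst + intermediate -> free catalyst + product; free catalyst + product -> spent catalyst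
- "hardly changes" means that all values lie within two and a half points (for a concentration: within two and a half percent of the largest)

1. amount of product at the end, in percent of the starting material charged for north-east, south-east, north-west, south-west, in this order
2. the course of these numbers from the first flask to the last (rises all the way / falls all the way / falls, then rises / rises, then falls / hardly changes)

In the alpha run, with [starting material] charged at 52 mM, the reading falls from 36.0% at 3.00 h to 3.2% at 10.0 h. That makes the half-life of the starting material, the time in which [starting material] halves, 2.00 h. The two parts of that stretch read 1.97 h and 2.03 h, so we take the decay as first-order.

Against this clock the alpha product curve has a clear form. It leaves the origin at an average 0.0460 h⁻¹ of the charge and steepens to 0.0630 h⁻¹ between 3.00 h and 6.00 h, passing the starting material on the way. By balance, the intermediate reads 54.8% at 6.00 h. Product overtakes it near 10.0 h, at 49.0% against 47.8%. Then comes the knee: the last stretch climbs at 0.0160 h⁻¹, and the run stops at 58.7% with 40.0% still intermediate. The curve is bending, but it has not gone flat.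

The time allowed, 15 h, is longer than the half-life and holds 7.48 of them, which leaves 0.559% of the starting material. The last alpha reading, 1.3%, stands above that, and we keep the count. A first-order half-life does not contain the charge, so we commit to this same remainder from 20 mM to 150 mM. Any difference along the row then lies in what becomes of the intermediate.

The forecast gives 71%, 63%, 53% and 43%, a course that falls all the way, on the ground that “Poisoning scales with concentration, while the early rates do not.”

The flasks give 69.4%, 62.1%, 52.3% and 42.4%: the course falls all the way, as forecast.

    free catalyst + added ligand ⇌ idle complex, settled at all times (K = 3.80 × 10⁵ M⁻¹)
    starting material → intermediate (k = 0.00570 min⁻¹)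
    free catalyst + intermediate → free catalyst + product (k = 370 M⁻¹ min⁻¹)
    free catalyst + product → spent catalyst (k = 0.150 M⁻¹ min⁻¹)

At 15.0 h, which is 7.48 half-lives by our count, north-east holds 0.592% starting material against our 0.559%, and south-west holds 0.592%. In south-west nearly all of the charge has therefore left the first step, yet 57.0% stands as intermediate, with 88.6% of the catalyst spent. The reaction of free catalyst with product to spent catalyst is the main reason for the product missing in south-west. The forecast's falling course would fail if that step were absent: the run without it turns the shape and lifts south-west from 42.4% to 79.5%.

The numbers in the tables were computed with constants of no real substance, noise included.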